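Readings and results come from a simulation for substances that don't exist; the scatter is artificial.

18.5 min: that was the lifetime of J, c_J divided by its rate of loss, at the end of Thursday's run, and I reckoned Friday's flask from it.

| flask | J | Q | time |
|---|---|---|---|
| Thursday's | 150 mM | 7.50 mM |  |
| Wednesday's | 300 mM | 7.50 mM |  |
| Tuesday's | 150 mM | 3.70 mM |  |
| Friday's | 60.0 mM | 7.50 mM | 17 min |

| Thursday's run: time / min | Thursday's run: [J] / mM | Wednesday's run: time / min | Wednesday's run: [J] / mM | Tuesday's run: time / min | Tuesday's run: [J] / mM |
|---|---|---|---|---|---|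
| 2.1 | 137.2 | 2.1 | 286.3 | 2.1 | 145.6 |
| 4.2 | 125.8 | 4.2 | 271.7 | 4.2 | 141.9 |
| 6.4 | 114.3 | 6.4 | 257.3 | 6.4 | 137.8 |
| 8.5 | 103.4 | 8.5 | 242.8 | 8.5 | 132.1 |
| 11 | 90.6 | 11 | 227.1 | 11 | 128.4 |
| 13 | 82.7 | 13 | 214.2 | 13 | 126.4 |
| 15 | 73.5 | 15 | 202.3 | 15 | 122.0 |
| 17 | 66.6 | 17 | 189.1 | 17 | 118.2 |

(standard deviation of a reading: 0.8 mM)

- Overall: J -> G, with Q as catalyst.
- Constant volume, constant temperature.
- Readings of a species count what is bound in complexes too.
- An order is taken over about fifteen percent of the charge, up and down.

- the exponent of [J] in the starting rate at the charge of the Thursday's run (at the point where two percent of the J have become G) (one fixed amount of G, the same in the runs compared)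
- the exponent of [Q] in the starting rate at the charge of the Thursday's run (at the point where two percent of the J have become G)
- J in the Friday's run at 17 min, as a share of the J charged

I ranked stretches of the runs by rate of loss of J, from fastest to slowest, and read each lifetime from the readings.

Wednesday's run, up to 8.5 min: rate 6.73 mM/min, mean c_J 271 mM, lifetime 40.2 min

Thursday's run, up to 4.2 min: rate 5.76 mM/min, mean c_J 138 mM, lifetime 23.9 min

Thursday's run, from 13 min to 17 min: rate 4.03 mM/min, mean c_J 74.6 mM, lifetime 18.5 min

Tuesday's run, up to 17 min, with 3.70 mM of Q: rate 1.87 mM/min, lifetime 71.4 min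

Tuesday's stretch was the slowest, and it had less Q, so it stood apart from Friday's flask. Down Wednesday's and Thursday's lines, c_J fell by a factor of 1.96 and then 1.85, yet the lifetime shortened by 1.68 and then only 1.29. In these readings the lifetime was levelling off.

Friday's flask held Thursday's Q and started at 60.0 mM, just below Thursday's last reading. I therefore held the lifetime flat, treating J as pseudo-first-order:

17 min / 18.5 min = 0.920 lifetimes, so J left = exp(−0.920) = 39.8%

The forecast, using the “Integrated Michaelis-Menten form”, gave orders of 0.35 in J and 1.4 in Q, and 26% for Friday (18% to 34%), lower than my 39.8%.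

The flask gave 42.6%, with orders of 0.34 in J and 1.3 in Q.

    Q + J ⇌ QJ, settled at all times (5.010 /M)
    QJ + J ⇌ QJ2, settled at all times (71.10 /M)
    QJ2 → G + QJ (1.296 /min)
    Q + Qa → Vo

Friday's 42.6% is 0.853 lifetimes of 19.9 min each, beside the 18.5 min read from Thursday's run. Friday's lifetime owes part of its length to the 1.86 mM of Q taken by Qa: without that conversion, Friday's run leaves 35.3% of its J, a mean lifetime of 16.3 min. Thursday's flask was charged with 2.03 times Tuesday's Q, yet the mean lifetime over the first quarter of the J charged was 70.2 min in Tuesday's run against 23.3 min in Thursday's, a factor of 3.01; at Thursday's charge the same conversion raises the apparent order in Q from 0.97 to 1.3.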